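Ring C of the flavanonol is cut at O1–C2 and at C4–C4a, which divides the target into a ring A phenol and a three-carbon epoxy amide that carries ring B and both stereocentres. The key step exploits the 1,3-relation of O1 and C4a on ring A (a phenoxide oxygen and its ortho carbon, made a dinucleophile as an O,C-dilithio species) and the matching 1,3-relation of the acyl carbon C4 and the benzylic epoxide carbon C2. In one flask the aryllithium is acylated at C4 and the phenol then opens the epoxide at C2, so the two halves are joined and ring C is closed with transfer of the epoxide's chirality to C2 and C3.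

Key step: step 8

Remark (assumption): flavanone numbering is used (O1, C2, C3, C4, C4a, C5 to C8, C8a). The samarium/(S)-BINOL catalyst of step 7 is taken to deliver the (2R,3S)-epoxide, by analogy with lanthanide–BINOL epoxidations of cinnamoyl amides; should the sense prove opposite, (R)-BINOL is used instead.

Step 1
Reactants: 1 phloroglucinol (benzene-1,3,5-triol)
Product: 2 3,5-bis(methoxymethoxy)phenol
Conditions: NaH (2.0 equiv), DMF, 0 °C; MOMCl (2.0 equiv), 0 → 25 °C; chromatography (mono- and tris-ethers recycled)
Reagents that add atoms: chloromethyl methyl ether (MOMCl), COCCl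
Why: Williamson-type O-alkylation of the phenoxide with two equivalents of MOMCl should give the bis-ether as the main component of a statistical mixture from which it is separable.

Step 2
Reactants: 2 3,5-bis(methoxymethoxy)phenol
Product: 3 2-iodo-3,5-bis(methoxymethoxy)phenol
Conditions: I2 (1.0 equiv), NaHCO3 (1.2 equiv), THF/H2O, 0 °C
Reagents that add atoms: iodine, [I][I]
Why: Electrophilic aromatic iodination of the phenoxide should go to one of the two equivalent carbons ortho to the free oxygen, which are less hindered than the carbon between the two OMOM groups, and one equivalent of iodine at 0 °C should stop it at mono-iodination.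

Step 3
Reactants: 3 2-iodo-3,5-bis(methoxymethoxy)phenol; 4 prenyl bromide (1-bromo-3-methylbut-2-ene)
Product: 5 2-iodo-3,5-bis(methoxymethoxy)-6-(3-methylbut-2-en-1-yl)phenol
Conditions: NaH (1.05 equiv), toluene, 0 °C; then 4 (1.1 equiv), 0 → 25 °C, dark
Reagents that add atoms: none
Why: Ortho C-allylation of a sodium phenoxide as a tight ion pair in a non-polar solvent should place the unrearranged prenyl group on the only free ortho carbon, the para carbon being shielded by two OMOM groups.

Step 4
Reactants: 6 4-bromophenol; 7 geranyl bromide ((2E)-1-bromo-3,7-dimethylocta-2,6-diene)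
Product: 8 4-bromo-2-[(2E)-3,7-dimethylocta-2,6-dien-1-yl]phenol
Conditions: NaH (1.0 equiv), toluene, 0 °C; then 7 (1.0 equiv), 25 °C
Reagents that add atoms: none
Why: The same ortho C-allylation of a sodium phenoxide in toluene should give the 2-geranylphenol, since the para position is blocked by bromine and substitution at the primary allylic carbon leaves the E double bond untouched.

Step 5
Reactants: 8 4-bromo-2-[(2E)-3,7-dimethylocta-2,6-dien-1-yl]phenol
Product: 9 4-bromo-2-[(2E)-3,7-dimethylocta-2,6-dien-1-yl]-1-(methoxymethoxy)benzene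
Conditions: NaH (1.1 equiv), THF, 0 °C; MOMCl (1.2 equiv), 0 → 25 °C
Reagents that add atoms: chloromethyl methyl ether (MOMCl), COCCl
Why: Williamson etherification of the phenoxide should give the MOM ether, which masks the acidic proton for the later organolithium step and can be removed together with the ring A acetals.

Step 6
Reactants: 9 4-bromo-2-[(2E)-3,7-dimethylocta-2,6-dien-1-yl]-1-(methoxymethoxy)benzene; 10 4-acryloylmorpholine
Product: 11 (2E)-3-{3-[(2E)-3,7-dimethylocta-2,6-dien-1-yl]-4-(methoxymethoxy)phenyl}-1-(morpholin-4-yl)prop-2-en-1-one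
Conditions: Pd(OAc)2 (3 mol%), P(o-tol)3 (6 mol%), NaOAc (1.5 equiv), DMF, 110 °C
Reagents that add atoms: none
Why: The Mizoroki–Heck reaction of the aryl bromide with the electron-poor acrylamide should give the E-cinnamamide, the trisubstituted geranyl alkenes being inert to carbopalladation.

Step 7
Reactants: 11 (2E)-3-{3-[(2E)-3,7-dimethylocta-2,6-dien-1-yl]-4-(methoxymethoxy)phenyl}-1-(morpholin-4-yl)prop-2-en-1-one
Product: 12 [(2R,3S)-3-{3-[(2E)-3,7-dimethylocta-2,6-dien-1-yl]-4-(methoxymethoxy)phenyl}oxiran-2-yl](morpholin-4-yl)methanone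
Conditions: Sm(O-i-Pr)3 (10 mol%), (S)-BINOL (10 mol%), Ph3As=O (10 mol%), TBHP (1.5 equiv, decane), 4 Å molecular sieves, THF, 25 °C
Reagents that add atoms: tert-butyl hydroperoxide, CC(C)(C)OO
Why: Catalytic asymmetric nucleophilic epoxidation (Weitz–Scheffer type) by a samarium peroxide in the BINOL pocket should add to one face of the samarium-bound unsaturated amide and close to the trans-(2R,3S)-epoxide, setting both stereocentres by catalyst control, while the electron-rich isolated alkenes do not react with a nucleophilic oxidant.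

Step 8
Reactants: 5 2-iodo-3,5-bis(methoxymethoxy)-6-(3-methylbut-2-en-1-yl)phenol; 12 [(2R,3S)-3-{3-[(2E)-3,7-dimethylocta-2,6-dien-1-yl]-4-(methoxymethoxy)phenyl}oxiran-2-yl](morpholin-4-yl)methanone
Product: 16 (2R,3R)-3-hydroxy-5,7-bis(methoxymethoxy)-2-[3-geranyl-4-(methoxymethoxy)phenyl]-8-prenylchroman-4-one, via dilithiated phenoxide 13 (not isolated), via tetrahedral dilithium adduct 14 (not isolated), via hydroxy epoxy ketone 15 (not isolated)
Conditions: 5 (1.2 equiv), MeLi (1.2 equiv), THF, −78 °C; t-BuLi (2.4 equiv), −78 °C; then 12 (1.0 equiv), −78 → −30 °C; then CF3CO2H (4.5 equiv), −78 → 0 °C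
Reagents that add atoms: none
Why: Deprotonation of 5 and iodine–lithium exchange give the O,C-dilithio species 13, whose carbanion (C4a) adds to the morpholine amide of 12 to give the chelated tetrahedral adduct 14 that cannot add a second time; acid releases morpholine and the ketone 15, whose free phenol (O1), now held beside the epoxide by the new C4–C4a bond, opens it at the benzylic carbon C2. The closest known reaction types are the acylation of lithium 2-lithiophenoxides by Weinreb-type amides and the acid-mediated cyclization of 2'-hydroxychalcone epoxides to trans-dihydroflavonols, merged here in one flask as a formal (3+3) annulation. Ring C closes by a 6-endo-tet opening of the epoxide. C3 keeps the R configuration of the epoxide carbon next to the carbonyl because its C–O bond is not touched, and C2 becomes R by inversion at the S-configured benzylic epoxide carbon; should the opening have cationic character, the fixed C3 centre still directs closure and acid equilibration to the more stable 2,3-trans isomer. The step needs exchange at iodine to outrun MOM-directed deprotonation (t-BuLi at −78 °C), 6-endo to beat 5-exo opening (the 4-alkoxyphenyl group makes the benzylic C–O bond the one that ionizes under acid), and closure through the oxygen flanked by the prenyl group, which is secured because it is the only unprotected oxygen of ring A.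

Step 9
Reactants: 16 (2R,3R)-3-hydroxy-5,7-bis(methoxymethoxy)-2-[3-geranyl-4-(methoxymethoxy)phenyl]-8-prenylchroman-4-one
Product: 17 sanggenol C ((2R,3R)-3,5,7-trihydroxy-2-{4-hydroxy-3-[(2E)-3,7-dimethylocta-2,6-dien-1-yl]phenyl}-8-(3-methylbut-2-en-1-yl)-2,3-dihydro-4H-chromen-4-one)
Conditions: HCl (1.25 M in MeOH), THF, 40 °C, monitored closely
Reagents that add atoms: none
Why: Acid-catalysed transacetalization to methanol should remove all three aryl MOM ethers under conditions mild enough for the prenyl and geranyl groups, and C2 and C3 should be unaffected because the 2,3-trans isomer is also the thermodynamic one.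

Compound list
1 | phloroglucinol | Oc1cc(O)cc(O)c1 | starting material
2 | 3,5-bis(methoxymethoxy)phenol | COCOc1cc(O)cc(OCOC)c1 | intermediate
3 | 2-iodo-3,5-bis(methoxymethoxy)phenol | COCOc1cc(OCOC)c(I)c(O)c1 | intermediate
4 | prenyl bromide | CC(C)=CCBr | starting material
5 | 2-iodo-3,5-bis(methoxymethoxy)-6-(3-methylbut-2-en-1-yl)phenol | Oc1c(I)c(OCOC)cc(OCOC)c1CC=C(C)C | intermediate
6 | 4-bromophenol | Oc1ccc(Br)cc1 | starting material
7 | geranyl bromide | CC(C)=CCC/C(C)=C/CBr | starting material
8 | 4-bromo-2-[(2E)-3,7-dimethylocta-2,6-dien-1-yl]phenol | CC(C)=CCC/C(C)=C/Cc1cc(Br)ccc1O | intermediate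
9 | 4-bromo-2-[(2E)-3,7-dimethylocta-2,6-dien-1-yl]-1-(methoxymethoxy)benzene | CC(C)=CCC/C(C)=C/Cc1cc(Br)ccc1OCOC | intermediate
10 | 4-acryloylmorpholine | C=CC(=O)N1CCOCC1 | starting material
11 | (2E)-3-{3-geranyl-4-(methoxymethoxy)phenyl}-1-(morpholin-4-yl)prop-2-en-1-one | CC(C)=CCC/C(C)=C/Cc1cc(/C=C/C(=O)N2CCOCC2)ccc1OCOC | intermediate
12 | [(2R,3S)-3-{3-geranyl-4-(methoxymethoxy)phenyl}oxiran-2-yl](morpholin-4-yl)methanone | CC(C)=CCC/C(C)=C/Cc1cc([C@@H]2O[C@H]2C(=O)N3CCOCC3)ccc1OCOC | intermediate
13 | lithium 2-lithio-3,5-bis(methoxymethoxy)-6-prenylphenoxide (dilithiated phenoxide) | [Li]Oc1c([Li])c(OCOC)cc(OCOC)c1CC=C(C)C | intermediate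
14 | tetrahedral dilithium adduct of 13 and 12 (hemiaminal carbon of undefined configuration) | CC(C)=CCC/C(C)=C/Cc1cc([C@@H]2O[C@H]2C(O[Li])(N3CCOCC3)c4c(O[Li])c(CC=C(C)C)c(OCOC)cc4OCOC)ccc1OCOC | intermediate
15 | [(2R,3S)-3-{3-geranyl-4-(methoxymethoxy)phenyl}oxiran-2-yl][2-hydroxy-4,6-bis(methoxymethoxy)-3-prenylphenyl]methanone (hydroxy epoxy ketone) | CC(C)=CCC/C(C)=C/Cc1cc([C@@H]2O[C@H]2C(=O)c3c(O)c(CC=C(C)C)c(OCOC)cc3OCOC)ccc1OCOC | intermediate
16 | (2R,3R)-3-hydroxy-5,7-bis(methoxymethoxy)-2-[3-geranyl-4-(methoxymethoxy)phenyl]-8-prenylchroman-4-one | CC(C)=CCC/C(C)=C/Cc1cc([C@H]2Oc3c(CC=C(C)C)c(OCOC)cc(OCOC)c3C(=O)[C@@H]2O)ccc1OCOC | intermediate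
17 | sanggenol C | CC(C)=CCC/C(C)=C/Cc1cc([C@H]2Oc3c(CC=C(C)C)c(O)cc(O)c3C(=O)[C@@H]2O)ccc1O | target

Total step count: 9 steps.
Longest linear sequence: 6 steps (from 4-bromophenol 6 through steps 4, 5, 6, 7, 8 and 9 to 17).

Steps most likely to fail

Step 8. The aggregated dilithio species may add too slowly to the amide or may instead remove the proton on the epoxide carbon next to the carbonyl. On the acid quench the phenol may attack that same carbon (5-exo) or the epoxide may rearrange by hydride shift before it is trapped. The fallback sets out from 5 and comes back to the route at 16, and forms the two bonds in separate operations. Compound 5 is silylated (TIPSOTf, 2,6-lutidine, CH2Cl2, 0 °C) to the triisopropylsilyl ether of 5 F1. Iodine–lithium exchange of F1 (t-BuLi, 2 equiv, Et2O, −78 °C) gives a monoanionic, more reactive aryllithium, which is added to 12 and should give, after aqueous NH4Cl, the 2'-silyloxy epoxy ketone F2. Fluoride (TBAF buffered with AcOH, THF, 0 °C, followed by a trace of acid if needed) then frees the phenol, which should close ring C to 16.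

Step 3. The phenoxide may be alkylated on oxygen instead of carbon, at the para carbon, or twice. The fallback sets out from 3 and comes back at 5, and replaces the ionic C-alkylation by a sigmatropic shift. Copper-catalysed O-alkylation of 3 with 3-chloro-3-methylbut-1-yne (CuCl2 cat., DBU, MeCN, 0 °C) should give the 1,1-dimethylpropargyl ether F3. Semi-hydrogenation (H2, Pd/CaCO3 poisoned with Pb(OAc)2, quinoline, EtOAc) should give the 1,1-dimethylallyl ether F4. An aromatic Claisen rearrangement (toluene, 80–110 °C) should then deliver the allyl unit, with allylic inversion, to the only free ortho carbon and so give 5.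

Step 9. Before the last acetal is gone, protic acid may close the prenyl group onto O7 (chroman formation) or the geranyl chain onto O4', or may cyclize the geranyl diene. The fallback sets out from 16 and comes back at 17, and avoids protic acid during the acetal cleavage. TMSOTf with 2,2'-bipyridyl (CH2Cl2, 0 °C) should exchange the three aryl MOM ethers for trimethylsilyl ethers, silylating the C3 hydroxyl as well, to give the tetrakis(trimethylsilyl) ether of sanggenol C F5. Mild methanolysis (MeOH, PPTS cat., 0 °C) should then give 17.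

Further compounds
F1 | step 8 | [2-iodo-3,5-bis(methoxymethoxy)-6-prenylphenoxy]triisopropylsilane | CC(C)[Si](Oc1c(I)c(OCOC)cc(OCOC)c1CC=C(C)C)(C(C)C)C(C)C
F2 | step 8 | [(2R,3S)-3-{3-geranyl-4-(methoxymethoxy)phenyl}oxiran-2-yl][4,6-bis(methoxymethoxy)-3-prenyl-2-(triisopropylsilyloxy)phenyl]methanone | CC(C)=CCC/C(C)=C/Cc1cc([C@@H]2O[C@H]2C(=O)c3c(O[Si](C(C)C)(C(C)C)C(C)C)c(CC=C(C)C)c(OCOC)cc3OCOC)ccc1OCOC
F3 | step 3 | 2-iodo-3,5-bis(methoxymethoxy)-1-(2-methylbut-3-yn-2-yloxy)benzene | C#CC(C)(C)Oc1c(I)c(OCOC)cc(OCOC)c1
F4 | step 3 | 2-iodo-3,5-bis(methoxymethoxy)-1-(2-methylbut-3-en-2-yloxy)benzene | C=CC(C)(C)Oc1c(I)c(OCOC)cc(OCOC)c1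
F5 | step 9 | tetrakis(trimethylsilyl) ether of sanggenol C | CC(C)=CCC/C(C)=C/Cc1cc([C@H]2Oc3c(CC=C(C)C)c(O[Si](C)(C)C)cc(O[Si](C)(C)C)c3C(=O)[C@@H]2O[Si](C)(C)C)ccc1O[Si](C)(C)C
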